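## Structural features

Numbered from the lactone carbonyl (C1) round the ring to the lactone carbinol (C19) and out along the side chain (C20–C24), the target is a 20-membered macrolactone whose C19 substituent is an E-propenyl unit ending in a trans-epoxide (C22–C23, both R). Inside the ring a trisubstituted trans-epoxide (C11–C12, both R, methyl on C12) is joined directly to the Z C13=C14 olefin and, through the C10 methylene, to a (6Z,8Z)-dienone, so both epoxides are vinylic and acid-sensitive. The western part is a Z 2-methyl-enoate (C1–C3), the C4 methine (S) and the C5 ketone. C4 lies between the ketone and the enoate and is the most easily epimerised centre. The eastern part carries the contiguous triad C17(OH)–C18(Me)–C19(O-acyl), all R, and the C15 methyl ether (S), which is 1,3-syn to the C17 hydroxyl. The real difficulty is to set four Z olefins (one trisubstituted and conjugated to the ester, two forming the dienone) next to two vinyl epoxides and the labile C4 centre, which forces the last operations to be mild and free of base. The key step uses the fact that tying O19 to C15 turns C15–C19 into a pyran in which the C17 oxygen, the C18 methyl and the C19 side chain are all cis. That ring is the direct product of an endo hetero-Diels–Alder reaction between a C15–C18 silyloxy diene and the C19–C24 dienal, which already holds every carbon of the side chain.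

## Logic of the disconnections

**45 back to 42.** No skeletal bond is cut. The C17 hydroxyl is traced to its silyl ether (44) and the C5 ketone to a silyl-protected carbinol (43, 42). The reason is that C4 would not survive base once C5 is a carbonyl, so the ketone is made after all C–C bonds. The gain is that every bond-forming step runs on a configurationally stable C4. The demand is selective release of the C5 oxygen beside the C17 silyl ether, a base-free oxidation, and a final desilylation that spares two vinyl epoxides.

**42 back to 41.** The Z C8=C9 olefin is traced to a C8≡C9 triple bond. The reason is that cis semi-reduction of a conjugated enyne gives the Z,Z-diene with fixed geometry at C6=C7. The gain is that the ring can be closed by a linear sp–sp2 coupling. The demand is a reduction that touches only the conjugated alkyne.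

**41 back to 40.** The ring bond C7–C8 is cut. It lies far from all stereocentres and joins a Z iodoalkene of fixed geometry to a terminal alkyne. The gain is an open-chain precursor. The demand is cyclisation at high dilution without alkyne homocoupling.

**40 back to 29 and 38.** The C2=C3 double bond is cut. Forming the Z enoate by olefination on a phosphonate that is already the C19 ester means that no Z 2-methyl-enoic acid ever has to be activated, which would invite Z-to-E isomerisation. The gain is a C8–C24 alcohol fragment, a two-carbon phosphonate and a C3–C7 aldehyde. The demand is high Z selectivity with an α-branched aldehyde and no epimerisation at C4.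

**29 back to 26 and 28; 28 back to 27.** The O19–C1 acyl bond is cut. The gain is a simple acylation of a hindered alcohol by a small acid. The demand is a coupling that leaves the epoxides alone. 28 comes from 27 by ester hydrolysis.

**38 back to 33 and 34; 33 back to 30.** The C4–C5 bond is cut as a syn aldol, through 37 and 36, which sets C4 by auxiliary control. C6–CH3 and C7–I are cut back to 30 through 32 by directed carbometalation. The gain is three commercial units. The demand is the correct absolute sense at C4; C5 is oxidised later and is free.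

**26 back to 23.** The C–O bonds of both epoxides are cut back to the E olefins C11=C12 and C22=C23, and the Z C13=C14 olefin is traced to the alkyne (25, 24). The gain is that one catalyst-controlled epoxidation creates four stereocentres. The demand is regioselection within the diene and a hydrogenation that leaves the silyl-capped C8≡C9 alkyne alone.

**23 back to 11 and 18.** The C14–C15 bond is cut, through 22, 21 and 20. An acetylide opens the lactone, and the resulting ynone allows reagent-controlled reduction at C15. The gain is a six-membered lactone and a C8–C14 enediyne. The demand is mono-addition, capture of the open chain, and 15S by catalyst control.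

**18 back to 12 and 16.** The C9–C10 bond is cut (17, 15, 14). The gain is two commercial alkynes. The demand is differentiation of the two alkyne termini, which is met by two different silyl groups.

**11 back to 7.** No skeletal bond is cut. The C15 lactone carbonyl is traced to the enol ether (10, 9) and the C17 carbinol to the ring ketone (8). The gain is that the ring serves as a template for C17. The demand is axial hydride delivery and hydration without allylic transposition.

**7 back to 4 and 5; 4 back to 1.** The bonds C18–C19 and O19–C15 are cut in one retro-cycloaddition, through 6. The gain is the largest of the route: one ring, two bonds, two stereocentres and the whole side chain from two small achiral partners. The demand is endo and facial control and reaction at C=O rather than at C=C of 5. 4 is traced through 3 to 1 by silylation and methylation.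

## Other disconnections considered

**Alternative 1:** The cut is the C13=C14 double bond. In the forward sense the acyclic diphenylsilylene-bridged diene A1, in which the C12 tertiary and the C15 secondary vinyl carbinols are tied through O–SiPh2–O, would undergo ring-closing metathesis with the second-generation Grubbs catalyst (H2IMes)(PCy3)Cl2Ru=CHPh to give the seven-membered silaketal A2.
- In its favour: a seven-membered ring can hold only a cis olefin, so the Z geometry is guaranteed by structure. On this point it is better than the semi-hydrogenation of step 17. The epoxide would then arise by SN2 closure of the C12 oxygen onto the C11 mesylate, which is stereospecific and needs no hydrogenation beside an epoxide.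
- Against it here: silylating a tertiary alcohol and closing a ring onto a fully substituted allylic carbon are both slow. C11, C12 and C15 each need their own asymmetric step. A2 still lacks C21–C24 and the C15 methyl ether. The Z iodoalkene must survive the ruthenium carbene.
- Comparison: on structure, A2 secures one olefin and one epoxide with certainty, while the chosen plan secures C17–C19 and the full side chain in one step but relies on catalyst control at C11, C12 and C15. On mechanism, a reversible metathesis under ring control stands against a cycloaddition followed by ynone reduction. On step economy the tether, mesylation and epoxide closure cost more operations than steps 12–17. The two ideas are compatible, since a C15 vinyl carbinol for A1 could be drawn from 11.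

**Alternative 2:** The cut is the C8–C9 bond at the alkyne level. The ester-linked diyne A3, with methyl-capped triple bonds at C8 and C9, would be closed by alkyne metathesis with a molybdenum alkylidyne such as [Mo(≡CC6H4OMe-4)(OSiPh3)3] to give the ring enyne A4 and but-2-yne. A4 would then be semi-reduced and desilylated.
- In its favour: the closure is remote from every stereocentre, tolerates olefins, epoxides and esters, cannot homocouple and is driven by loss of a volatile alkyne. As a ring-closing event it is better than the palladium/copper coupling of step 27.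
- Against it here: A3 must already contain the Z 2-methyl-enoate ester and the C5 ketone. That means either esterifying a Z enoic acid with the hindered C19 alcohol or carrying the labile C4 centre through several steps. Two propynyl groups must be installed, and the last reduction acts on an enyne conjugated to the ketone beside C4.
- Comparison: both plans pass through the same kind of 8,9-didehydro macrocycle (41 and A4) and both need a Z-selective semi-reduction; they are equal on that point. They differ upstream, where the chosen plan makes C15–C24 by cycloaddition and forms the Z enoate as the ester. The eastern alcohol of A3 could be made by steps 3–18, so alternative 2 competes only with steps 26–28, at a similar step count.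

**Alternative 3:** The cut is the C2=C3 double bond. The methacrylate diene A5 would undergo ring-closing metathesis with the second-generation Grubbs catalyst to give the six-membered unsaturated lactone A6, in which the ring enforces the Z enoate.
- In its favour: geometric control is complete, which is better than the kinetic selectivity of step 26. The sequence to A6 is short (crotylation, acylation, metathesis). The lactone masks the C5 hydroxyl and the C1 carboxyl at once. C4 is set by crotylation, equal in reliability to the aldol of step 23.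
- Against it here: metathesis onto an electron-poor 1,1-disubstituted methacrylate is demanding. Opening A6 gives a Z hydroxy acid that recloses readily, so C5 must be capped or oxidised first. The acid must then be activated for esterification with the C19 alcohol, which reopens the isomerisation risk that step 26 avoids.
- Comparison: on structure both deliver C1–C7 with the Z iodoalkene. On mechanism, ring-controlled metathesis stands against kinetic olefination. On step economy A6 is reached faster than 38, but lactone opening, protection and esterification cancel the advantage, whereas step 26 forms the olefin and joins the fragments in one operation. The idea concerns the western fragment only and is compatible with the chosen key step.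

Key step: step 3

Assumption: the (1S,2R)-configured chromium catalyst is taken to expose the Si face of the bound aldehyde; if its sense is the opposite, the mirror-image (1R,2S) complex is used and nothing else changes.
Assumption: 20 is drawn as the open hydroxy ynone although it may equilibrate with its cyclic hemiketal; the silylation of step 13 drains the open form.
Remark: the configurations of 7 and 8 were checked atom by atom against the target (cis C18/C19; C17, C18, C19 all cis in the pyran, all R in the target) and needed no correction.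

## Route

Step 1
Reactants: 1 (E)-4-methoxybut-3-en-2-one
Product: 3 (E)-1-methoxypent-1-en-3-one, via lithium dienolate 2 (not isolated)
Conditions: LiN(SiMe3)2, THF, −78 °C; MeI, −78 to −30 °C
Reagents that add atoms: iodomethane, CI
Why: Kinetic deprotonation of the vinylogous ester occurs at the methyl ketone (α′) position and the cross-conjugated lithium enolate is C-methylated (α′-alkylation of a vinylogous ester); low temperature and one equivalent of base limit double alkylation.

Step 2
Reactants: 3 (E)-1-methoxypent-1-en-3-one
Product: 4 (1E,3Z)-1-methoxy-3-(triethylsilyloxy)penta-1,3-diene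
Conditions: Et3SiOTf, Et3N, Et2O, 0 °C to rt
Reagents that add atoms: triethylsilyl trifluoromethanesulfonate, CC[Si](CC)(CC)OS(=O)(=O)C(F)(F)F
Why: Soft enolisation of an ethyl ketone with a silyl triflate and triethylamine gives the Z silyl enol ether, the geometry needed for the cis product; the triethylsilyl ether is kept because it is more robust to handling than the trimethylsilyl analogue.

Step 3
Reactants: 4 (1E,3Z)-1-methoxy-3-(triethylsilyloxy)penta-1,3-diene; 5 sorbaldehyde
Product: 7 (2R,3S)-3-methyl-2-[(1E,3E)-penta-1,3-dienyl]-2,3-dihydro-4H-pyran-4-one, via silyl enol ether cycloadduct 6 (not isolated)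
Conditions: [CrCl(L)] (5 mol %; L = dianion of the Schiff base of (1S,2R)-1-aminoindan-2-ol and 3-(1-adamantyl)-2-hydroxy-5-methylbenzaldehyde), 4 Å MS, minimal acetone, rt; then CF3CO2H, CH2Cl2, 0 °C
Reagents that add atoms: none
Why: The trivalent chromium centre binds the carbonyl oxygen of 5 and the electron-rich diene 4 adds in a concerted, asynchronous [4+2] cycloaddition in which C18–C19 forms ahead of O19–C15; this is the known chromium–Schiff-base hetero-Diels–Alder reaction of 1-methoxy-3-silyloxy dienes with aldehydes, applied to a dienal. The six-membered dihydropyran ring is closed by the cycloaddition itself, both ring bonds being made in one pericyclic event, and trifluoroacetic acid then converts 6 into the enone 7 with loss of methanol and the silyl group. C19 is set by the catalyst, whose ligand shields one face of the bound aldehyde so that the diene adds to the Si face (19R). C18 is set relative to C19 by the endo transition state together with the Z geometry of the silyl enol ether, which places the methyl cis to the side chain. The step needs reaction at C=O and not at the C=C bonds of 5, which is secured because the oxygen-bound Lewis acid activates only the carbonyl and the silyloxy diene is far more reactive than the dienal in either diene or oxadiene role. The acid treatment is kept short and cold so that C18, now alpha to the ketone, does not equilibrate to the trans isomer.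

Step 4
Reactants: 7 (2R,3S)-3-methyl-2-[(1E,3E)-penta-1,3-dienyl]-2,3-dihydro-4H-pyran-4-one
Product: 8 (2R,3R,4R)-3-methyl-2-[(1E,3E)-penta-1,3-dienyl]-3,4-dihydro-2H-pyran-4-ol (all-cis)
Conditions: NaBH4, CeCl3·7H2O, MeOH, −78 to −40 °C
Reagents that add atoms: none
Why: Luche reduction gives clean 1,2-addition to the vinylogous ester; in the half-chair with the C19 side chain equatorial and the C18 methyl axial, hydride enters axially opposite the methyl and gives the equatorial C17 alcohol cis to both neighbours (17R).

Step 5
Reactants: 8 all-cis glycal alcohol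
Product: 9 tert-butyldimethylsilyl ether of 8 (C17–OTBS)
Conditions: t-BuMe2SiCl, imidazole, DMF, 0 °C to rt
Reagents that add atoms: tert-butylchlorodimethylsilane, CC(C)(C)[Si](C)(C)Cl
Why: Standard silylation of a secondary allylic alcohol; this group is chosen because it must outlast the fluoride treatment of step 18 and fall only in the last step.

Step 6
Reactants: 9 silylated glycal
Product: 10 (4R,5S,6R)-4-(tert-butyldimethylsilyloxy)-5-methyl-6-[(1E,3E)-penta-1,3-dienyl]tetrahydropyran-2-ol (anomer mixture)
Conditions: PPh3·HBr (5 mol %), THF/H2O (10:1), rt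
Reagents that add atoms: water, O
Why: Acid-catalysed hydration of the enol ether: protonation at C16 gives the oxocarbenium ion and water adds at C15; the mild phosphonium acid and the poor leaving ability of the silyloxy group disfavour allylic transposition.

Step 7
Reactants: 10 lactol
Product: 11 (4R,5S,6R)-4-(tert-butyldimethylsilyloxy)-5-methyl-6-[(1E,3E)-penta-1,3-dienyl]tetrahydropyran-2-one
Conditions: Pr4N[RuO4] (5 mol %), N-methylmorpholine N-oxide, 4 Å MS, CH2Cl2, rt
Reagents that add atoms: none
Why: Ley–Griffith oxidation of a lactol to the lactone under neutral conditions, which leaves the diene and the silyl ether untouched.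

Step 8
Reactants: 12 (E)-3-methylpent-2-en-4-yn-1-ol
Product: 14 (E)-3-methyl-5-(trimethylsilyl)pent-2-en-4-yn-1-ol, via bis-silylated enynol 13 (not isolated)
Conditions: n-BuLi (2.2 equiv), THF, −78 °C; Me3SiCl (2.3 equiv), −78 °C to rt; then 1 M HCl, rt
Reagents that add atoms: chlorotrimethylsilane, C[Si](C)(C)Cl
Why: Double deprotonation (O–H and alkyne C–H) and double silylation, after which aqueous acid cleaves only the O–Si bond; the alkynylsilane blocks C14 during steps 9 and 10.

Step 9
Reactants: 14 (E)-3-methyl-5-(trimethylsilyl)pent-2-en-4-yn-1-ol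
Product: 15 (E)-(5-bromo-3-methylpent-3-en-1-ynyl)trimethylsilane
Conditions: CBr4, PPh3, CH2Cl2, 0 °C
Reagents that add atoms: tetrabromomethane, BrC(Br)(Br)Br
Why: Appel bromination of a primary allylic alcohol under neutral conditions with retention of the olefin geometry.

Step 10
Reactants: 15 (E)-(5-bromo-3-methylpent-3-en-1-ynyl)trimethylsilane; 16 ethynyltriisopropylsilane
Product: 17 (E)-triisopropyl[5-methyl-7-(trimethylsilyl)hept-4-ene-1,6-diynyl]silane
Conditions: CuI (20 mol %), K2CO3, n-Bu4NCl (10 mol %), dry DMF, rt
Reagents that add atoms: none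
Why: Copper-catalysed alkynylation of a primary allylic bromide; the copper acetylide substitutes at the unhindered C10 terminus and gives the skipped enyne (C9–C10) with E geometry retained, attack at the fully substituted C12 terminus being sterically disfavoured.

Step 11
Reactants: 17 bis-silylated enediyne
Product: 18 (E)-triisopropyl(5-methylhept-4-ene-1,6-diynyl)silane
Conditions: K2CO3 (0.3 equiv), MeOH/THF (2:1), 0 °C
Reagents that add atoms: none
Why: Methanolysis cleaves the alkynyl–SiMe3 bond while the bulky triisopropylsilyl alkyne is inert, so only C14 is unmasked; the short cold treatment avoids isomerisation of the skipped enyne.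

Step 12
Reactants: 18 (E)-triisopropyl(5-methylhept-4-ene-1,6-diynyl)silane; 11 lactone
Product: 20 C8–C24 hydroxy ynone (C15 ketone; C19–OH; C17–OTBS; C8–Si(i-Pr)3), via lithium acetylide 19 (not isolated)
Conditions: 18, n-BuLi, THF, −78 °C; then 11, −78 °C; AcOH, −78 °C
Reagents that add atoms: none
Why: Acetylide addition to a δ-lactone forms C14–C15; the lithium hemiketal alkoxide is stable at −78 °C, which prevents a second addition, and opens on protonation to the hydroxy ynone, while the cold acidic quench avoids elimination of the C17 silyloxy group.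

Step 13
Reactants: 20 C8–C24 hydroxy ynone
Product: 21 C19 triethylsilyl ether of 20
Conditions: Et3SiCl, imidazole, DMAP (cat.), CH2Cl2, 0 °C
Reagents that add atoms: chlorotriethylsilane, CC[Si](Cl)(CC)CC
Why: Silylation of the C19 carbinol traps the open-chain form; the triethylsilyl group is chosen so that fluoride removes it together with the alkynylsilane in step 18 while the C17 ether stays.

Step 14
Reactants: 21 silylated ynone
Product: 22 (15S)-propargylic alcohol (C15–OH; other groups as in 21)
Conditions: Ru[(S,S)-TsNCHPhCHPhNH](p-cymene) (3 mol %), i-PrOH, rt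
Reagents that add atoms: none
Why: Noyori asymmetric transfer hydrogenation of an alkynyl ketone, in which the alkynyl group takes the place normally held by aryl, so the (S,S) catalyst gives the S propargylic alcohol (15S, 1,3-syn to O17); reagent control overrides the C17 centre and the base-free conditions spare the β-silyloxy ynone.

Step 15
Reactants: 22 (15S)-propargylic alcohol
Product: 23 C15 methyl ether of 22
Conditions: Me3OBF4, 1,8-bis(dimethylamino)naphthalene, 4 Å MS, CH2Cl2, 0 °C to rt
Reagents that add atoms: trimethyloxonium tetrafluoroborate, C[O+](C)C.F[B-](F)(F)F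
Why: O-Methylation with a Meerwein salt and a non-nucleophilic proton scavenger avoids alkoxide formation and hence silyl migration from O17.

Step 16
Reactants: 23 C15 methyl ether
Product: 24 bis-epoxide of 23 ((11R,12R)-11,12-epoxide and (22R,23R)-22,23-epoxide)
Conditions: D-fructose-derived Shi ketone (0.6 equiv), KHSO5 (as 2KHSO5·KHSO4·K2SO4), K2CO3, n-Bu4NHSO4, MeCN/CH2(OMe)2/aq. Na2B4O7–Na2EDTA buffer, −5 to 0 °C
Reagents that add atoms: potassium peroxymonosulfate, [K+].[O-]S(=O)(=O)OO
Why: Shi epoxidation: the chiral dioxirane epoxidises the trisubstituted enyne olefin and the distal, more electron-rich olefin of the diene, the proximal one being deactivated and shielded by the C19 silyloxy group and further deactivated once the vinyl epoxide has formed. The spiro transition state of this ketone enantiomer gives R,R epoxides from trans and trisubstituted olefins, which corresponds to 11R,12R and 22R,23R; alkynes are inert.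

Step 17
Reactants: 24 bis-epoxy diyne
Product: 25 (13Z)-alkene from 24 (C8≡C9–Si(i-Pr)3 retained)
Conditions: H2 (1 atm), Pd/CaCO3 poisoned with Pb(OAc)2, quinoline, EtOAc, rt
Reagents that add atoms: none
Why: Lindlar semi-hydrogenation adds hydrogen syn to the internal alkyne and gives the Z olefin; the triisopropylsilyl-capped alkyne is too hindered to react at a comparable rate, and quinoline suppresses over-reduction and hydrogenolysis of the propargylic epoxide.

Step 18
Reactants: 25 (13Z)-alkene
Product: 26 C8–C24 alcohol (terminal alkyne at C8; C19–OH; C17–OTBS)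
Conditions: n-Bu4NF, AcOH (1:1), THF, 0 °C to rt
Reagents that add atoms: none
Why: Fluoride cleaves the alkynyl C–Si bond and the triethylsilyl ether much faster than the secondary tert-butyldimethylsilyl ether; acetic acid buffers the alkoxide and suppresses silyl migration from O17 to O19.

Step 19
Reactants: 27 ethyl 2-[bis(2,2,2-trifluoroethoxy)phosphoryl]propanoate
Product: 28 2-[bis(2,2,2-trifluoroethoxy)phosphoryl]propanoic acid
Conditions: LiOH·H2O (1.05 equiv), THF/H2O, 0 °C; then 1 M HCl
Reagents that add atoms: lithium hydroxide, [Li+].[OH-]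
Why: Saponification with one equivalent of hydroxide at 0 °C attacks the carboxylic ester faster than the phosphonate esters; the acid is racemic at C2, which is of no consequence because C2 becomes sp2.

Step 20
Reactants: 26 C8–C24 alcohol; 28 phosphonopropanoic acid
Product: 29 C19 2-[bis(2,2,2-trifluoroethoxy)phosphoryl]propanoate of 26 (C2 epimers)
Conditions: EDC·HCl, DMAP (0.2 equiv), CH2Cl2, 0 °C to rt
Reagents that add atoms: none
Why: Steglich-type esterification: the carbodiimide-activated phosphono acid acylates the hindered C19 alcohol without touching the epoxides; C1–C2 is installed before the olefin is made, so no Z enoic acid is ever activated.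

Step 21
Reactants: 30 prop-2-yn-1-ol
Product: 32 (Z)-3-iodo-2-methylprop-2-en-1-ol, via alkenylmagnesium alkoxide 31 (not isolated)
Conditions: MeMgBr (3 equiv), CuI (10 mol %), THF/Et2O, −10 °C to rt; then I2, −10 °C
Reagents that add atoms: methylmagnesium bromide, C[Mg]Br; iodine, II
Why: Copper-catalysed carbomagnesiation of propargyl alcohol: the magnesium alkoxide directs anti addition, placing methyl on C6 and magnesium on C7 cis to the CH2O group, and iodinolysis with retention gives the Z iodoalkene.

Step 22
Reactants: 32 (Z)-3-iodo-2-methylprop-2-en-1-ol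
Product: 33 (Z)-3-iodo-2-methylprop-2-enal
Conditions: MnO2 (activated, excess), CH2Cl2, rt; solution used at once
Reagents that add atoms: none
Why: MnO2 oxidises the allylic alcohol to the enal under neutral conditions; immediate use avoids Z-to-E isomerisation of the enal.

Step 23
Reactants: 34 (R)-4-benzyl-3-propanoyl-1,3-thiazolidine-2-thione; 33 (Z)-3-iodo-2-methylprop-2-enal
Product: 36 (R)-4-benzyl-3-[(2R,3R,4Z)-3-hydroxy-5-iodo-2,4-dimethylpent-4-enoyl]-1,3-thiazolidine-2-thione, via chlorotitanium enolate 35 (not isolated)
Conditions: 34, TiCl4, i-Pr2NEt, N-methylpyrrolidin-2-one, CH2Cl2, 0 °C; then 33, −78 to 0 °C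
Reagents that add atoms: none
Why: Titanium-mediated syn aldol of an N-propanoyl thiazolidinethione in the Evans syn sense: the Z enolate reacts through a closed chair transition state and the (R)-benzyl auxiliary directs the aldehyde to the enolate face that gives the required C4 configuration and the syn C5 carbinol. C5 is oxidised later, so only C4 matters.

Step 24
Reactants: 36 aldol adduct
Product: 37 triethylsilyl ether of 36 (C5–OSiEt3)
Conditions: Et3SiOTf, 2,6-lutidine, CH2Cl2, −78 °C
Reagents that add atoms: triethylsilyl trifluoromethanesulfonate, CC[Si](CC)(CC)OS(=O)(=O)C(F)(F)F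
Why: Silylation of the hindered secondary alcohol with the triflate prevents retro-aldol and supplies the group that is removed selectively in step 29.

Step 25
Reactants: 37 silylated aldol adduct
Product: 38 (2R,3R,4Z)-5-iodo-2,4-dimethyl-3-(triethylsilyloxy)pent-4-enal
Conditions: i-Bu2AlH, CH2Cl2, −78 °C
Reagents that add atoms: none
Why: N-Acyl thiazolidinethiones are reduced by i-Bu2AlH to the aldehyde through a stable tetrahedral aluminium hemiaminal; the auxiliary is released on work-up and the α-centre is not epimerised at −78 °C.

Step 26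
Reactants: 29 phosphonate ester; 38 C3–C7 aldehyde
Product: 40 open-chain (2Z)-enoate (C7 iodoalkene; C8 terminal alkyne; C5–OSiEt3; C17–OTBS), via potassium phosphonate 39 (not isolated)
Conditions: 29, KN(SiMe3)2 (1.0 equiv), 18-crown-6, THF, −78 °C; then 38, −78 °C
Reagents that add atoms: none
Why: Still–Gennari olefination: the potassium phosphonate bearing electron-poor trifluoroethoxy groups adds to the aldehyde and the oxaphosphetane eliminates faster than it equilibrates, giving the Z trisubstituted enoate; one equivalent of base leaves the terminal alkyne and C4 untouched.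

Step 27
Reactants: 40 open-chain iodoalkene–alkyne
Product: 41 20-membered 8,9-didehydro macrocycle (C5–OSiEt3; C17–OTBS)
Conditions: Pd(PPh3)4 (20 mol %), CuI (40 mol %), i-Pr2NH, degassed THF (1 mM, slow addition), rt
Reagents that add atoms: none
Why: Intramolecular Sonogashira coupling: oxidative addition of zerovalent palladium into the Z C7–I bond, transmetalation from the copper acetylide at C8 and reductive elimination close the ring with retention of the C6=C7 geometry; high dilution favours cyclisation over oligomerisation.

Step 28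
Reactants: 41 macrocyclic enyne
Product: 42 (6Z,8Z)-diene macrocycle (C5–OSiEt3; C17–OTBS)
Conditions: Zn activated with Cu(OAc)2 and AgNO3, MeOH/H2O (1:1), 35 °C
Reagents that add atoms: none
Why: Boland-type reduction: activated zinc in aqueous methanol reduces the alkyne of a conjugated enyne by syn delivery of hydrogen and gives the Z olefin without hydrogen gas, so isolated olefins, the enoate and the epoxides are not expected to react.

Step 29
Reactants: 42 (6Z,8Z)-diene macrocycle
Product: 43 C5 alcohol (C17–OTBS retained)
Conditions: HF·pyridine, pyridine, THF, 0 °C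
Reagents that add atoms: none
Why: Buffered HF·pyridine removes the triethylsilyl ether at C5 faster than the tert-butyldimethylsilyl ether at C17; the pyridine buffer protects the vinyl epoxides and prevents ionisation of the dienylic C5–O bond.

Step 30
Reactants: 43 C5 alcohol
Product: 44 17-O-tert-butyldimethylsilyl ether of the target (C5 ketone)
Conditions: Dess–Martin periodinane, NaHCO3, CH2Cl2, 0 °C to rt
Reagents that add atoms: none
Why: Dess–Martin oxidation under bicarbonate buffer converts the C5 carbinol into the ketone without any base strong enough to epimerise C4 or isomerise the Z,Z-dienone.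

Step 31
Reactants: 44 silyl ether of the target
Product: 45 CNP0173711.1 (target)
Conditions: HF·pyridine, pyridine, THF, 0 °C to rt
Reagents that add atoms: none
Why: Fluoride-mediated cleavage of the last silyl ether under buffered, non-basic conditions releases the C17 alcohol while C4 and both epoxides are preserved.

## Compound list

1 | (E)-4-methoxybut-3-en-2-one | CO/C=C/C(C)=O | starting material
2 | lithium (E)-4-methoxybuta-1,3-dien-2-olate | [Li+].[O-]C(=C)/C=C/OC | intermediate
3 | (E)-1-methoxypent-1-en-3-one | CCC(=O)/C=C/OC | intermediate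
4 | (1E,3Z)-1-methoxy-3-(triethylsilyloxy)penta-1,3-diene (C15–C18) | C/C=C(O[Si](CC)(CC)CC)/C=C/OC | intermediate
5 | sorbaldehyde, (2E,4E)-hexa-2,4-dienal (C19–C24) | C/C=C/C=C/C=O | starting material
6 | (2R,5S,6R)-2-methoxy-5-methyl-6-[(1E,3E)-penta-1,3-dienyl]-4-(triethylsilyloxy)-5,6-dihydro-2H-pyran (all-cis cycloadduct) | C/C=C/C=C/[C@H]1O[C@@H](OC)C=C(O[Si](CC)(CC)CC)[C@H]1C | intermediate
7 | (2R,3S)-3-methyl-2-[(1E,3E)-penta-1,3-dienyl]-2,3-dihydro-4H-pyran-4-one (cis; C15–C24) | C/C=C/C=C/[C@H]1OC=CC(=O)[C@H]1C | intermediate
8 | (2R,3R,4R)-3-methyl-2-[(1E,3E)-penta-1,3-dienyl]-3,4-dihydro-2H-pyran-4-ol (all-cis) | C/C=C/C=C/[C@H]1OC=C[C@@H](O)[C@H]1C | intermediate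
9 | (2R,3S,4R)-4-(tert-butyldimethylsilyloxy)-3-methyl-2-[(1E,3E)-penta-1,3-dienyl]-3,4-dihydro-2H-pyran | C/C=C/C=C/[C@H]1OC=C[C@@H](O[Si](C)(C)C(C)(C)C)[C@H]1C | intermediate
10 | (4R,5S,6R)-4-(tert-butyldimethylsilyloxy)-5-methyl-6-[(1E,3E)-penta-1,3-dienyl]tetrahydropyran-2-ol (anomer mixture) | C/C=C/C=C/[C@H]1OC(O)C[C@@H](O[Si](C)(C)C(C)(C)C)[C@H]1C | intermediate
11 | (4R,5S,6R)-4-(tert-butyldimethylsilyloxy)-5-methyl-6-[(1E,3E)-penta-1,3-dienyl]tetrahydropyran-2-one | C/C=C/C=C/[C@H]1OC(=O)C[C@@H](O[Si](C)(C)C(C)(C)C)[C@H]1C | intermediate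
12 | (E)-3-methylpent-2-en-4-yn-1-ol (C10–C14) | C#C/C(C)=C/CO | starting material
13 | (E)-trimethyl[3-methyl-5-(trimethylsilyloxy)pent-3-en-1-ynyl]silane | C[Si](C)(C)C#C/C(C)=C/CO[Si](C)(C)C | intermediate
14 | (E)-3-methyl-5-(trimethylsilyl)pent-2-en-4-yn-1-ol | C[Si](C)(C)C#C/C(C)=C/CO | intermediate
15 | (E)-(5-bromo-3-methylpent-3-en-1-ynyl)trimethylsilane | C[Si](C)(C)C#C/C(C)=C/CBr | intermediate
16 | ethynyltriisopropylsilane (C8–C9) | C#C[Si](C(C)C)(C(C)C)C(C)C | starting material
17 | (E)-triisopropyl[5-methyl-7-(trimethylsilyl)hept-4-ene-1,6-diynyl]silane | C[Si](C)(C)C#C/C(C)=C/CC#C[Si](C(C)C)(C(C)C)C(C)C | intermediate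
18 | (E)-triisopropyl(5-methylhept-4-ene-1,6-diynyl)silane (C8–C14) | C#C/C(C)=C/CC#C[Si](C(C)C)(C(C)C)C(C)C | intermediate
19 | lithium acetylide of 18 (lithium at C14) | [Li+].[C-]#C/C(C)=C/CC#C[Si](C(C)C)(C(C)C)C(C)C | intermediate
20 | (4E,10R,11S,12R,13E,15E)-10-(tert-butyldimethylsilyloxy)-12-hydroxy-5,11-dimethyl-1-(triisopropylsilyl)heptadeca-4,13,15-triene-1,6-diyn-8-one (C8–C24 hydroxy ynone) | C/C=C/C=C/[C@@H](O)[C@H](C)[C@H](O[Si](C)(C)C(C)(C)C)CC(=O)C#C/C(C)=C/CC#C[Si](C(C)C)(C(C)C)C(C)C | intermediate
21 | (4E,10R,11R,12R,13E,15E)-10-(tert-butyldimethylsilyloxy)-5,11-dimethyl-12-(triethylsilyloxy)-1-(triisopropylsilyl)heptadeca-4,13,15-triene-1,6-diyn-8-one | C/C=C/C=C/[C@@H](O[Si](CC)(CC)CC)[C@H](C)[C@H](O[Si](C)(C)C(C)(C)C)CC(=O)C#C/C(C)=C/CC#C[Si](C(C)C)(C(C)C)C(C)C | intermediate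
22 | (4E,8S,10R,11R,12R,13E,15E)-10-(tert-butyldimethylsilyloxy)-5,11-dimethyl-12-(triethylsilyloxy)-1-(triisopropylsilyl)heptadeca-4,13,15-triene-1,6-diyn-8-ol (15S in target numbering) | C/C=C/C=C/[C@@H](O[Si](CC)(CC)CC)[C@H](C)[C@H](O[Si](C)(C)C(C)(C)C)C[C@H](O)C#C/C(C)=C/CC#C[Si](C(C)C)(C(C)C)C(C)C | intermediate
23 | C15 methyl ether of 22 (15S; other centres unchanged) | C/C=C/C=C/[C@@H](O[Si](CC)(CC)CC)[C@H](C)[C@H](O[Si](C)(C)C(C)(C)C)C[C@H](OC)C#C/C(C)=C/CC#C[Si](C(C)C)(C(C)C)C(C)C | intermediate
24 | bis-epoxide of 23 with (11R,12R)-11,12-epoxide and (22R,23R)-22,23-epoxide (target numbering) | C[C@H]1O[C@@H]1/C=C/[C@@H](O[Si](CC)(CC)CC)[C@H](C)[C@H](O[Si](C)(C)C(C)(C)C)C[C@H](OC)C#C[C@@]1(C)O[C@@H]1CC#C[Si](C(C)C)(C(C)C)C(C)C | intermediate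
25 | (13Z)-alkene from 24 (cis C13=C14; C8≡C9–Si(i-Pr)3 retained) | C[C@H]1O[C@@H]1/C=C/[C@@H](O[Si](CC)(CC)CC)[C@H](C)[C@H](O[Si](C)(C)C(C)(C)C)C[C@H](OC)/C=C\[C@@]1(C)O[C@@H]1CC#C[Si](C(C)C)(C(C)C)C(C)C | intermediate
26 | C8–C24 alcohol: 25 without the C19 triethylsilyl and C8 triisopropylsilyl groups (terminal alkyne; C19–OH; C17–OTBS) | C[C@H]1O[C@@H]1/C=C/[C@@H](O)[C@H](C)[C@H](O[Si](C)(C)C(C)(C)C)C[C@H](OC)/C=C\[C@@]1(C)O[C@@H]1CC#C | intermediate
27 | ethyl 2-[bis(2,2,2-trifluoroethoxy)phosphoryl]propanoate (racemic) | CCOC(=O)C(C)P(=O)(OCC(F)(F)F)OCC(F)(F)F | starting material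
28 | 2-[bis(2,2,2-trifluoroethoxy)phosphoryl]propanoic acid (racemic; C1–C2 and the C2 methyl) | OC(=O)C(C)P(=O)(OCC(F)(F)F)OCC(F)(F)F | intermediate
29 | C19 2-[bis(2,2,2-trifluoroethoxy)phosphoryl]propanoate of 26 (C2 epimers) | C[C@H]1O[C@@H]1/C=C/[C@@H](OC(=O)C(C)P(=O)(OCC(F)(F)F)OCC(F)(F)F)[C@H](C)[C@H](O[Si](C)(C)C(C)(C)C)C[C@H](OC)/C=C\[C@@]1(C)O[C@@H]1CC#C | intermediate
30 | prop-2-yn-1-ol (C5–C7) | C#CCO | starting material
31 | (Z)-bromomagnesium 3-(bromomagnesio)-2-methylprop-2-en-1-olate | Br[Mg]/C=C(/C)CO[Mg]Br | intermediate
32 | (Z)-3-iodo-2-methylprop-2-en-1-ol | OC/C(C)=C\I | intermediate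
33 | (Z)-3-iodo-2-methylprop-2-enal | O=C/C(C)=C\I | intermediate
34 | (R)-4-benzyl-3-propanoyl-1,3-thiazolidine-2-thione (C3–C4 and the C4 methyl) | CCC(=O)N1[C@H](Cc2ccccc2)CSC1=S | starting material
35 | (Z)-trichlorotitanium enolate of 34 | C/C=C(\O[Ti](Cl)(Cl)Cl)N1[C@H](Cc2ccccc2)CSC1=S | intermediate
36 | (R)-4-benzyl-3-[(2R,3R,4Z)-3-hydroxy-5-iodo-2,4-dimethylpent-4-enoyl]-1,3-thiazolidine-2-thione | O=C([C@H](C)[C@@H](O)/C(C)=C\I)N1[C@H](Cc2ccccc2)CSC1=S | intermediate
37 | triethylsilyl ether of 36 | O=C([C@H](C)[C@@H](O[Si](CC)(CC)CC)/C(C)=C\I)N1[C@H](Cc2ccccc2)CSC1=S | intermediate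
38 | (2R,3R,4Z)-5-iodo-2,4-dimethyl-3-(triethylsilyloxy)pent-4-enal (C3–C7) | O=C[C@H](C)[C@@H](O[Si](CC)(CC)CC)/C(C)=C\I | intermediate
39 | potassium salt of 29 (carbanion at C2) | C[C@H]1O[C@@H]1/C=C/[C@@H](OC(=O)[C-](C)P(=O)(OCC(F)(F)F)OCC(F)(F)F)[C@H](C)[C@H](O[Si](C)(C)C(C)(C)C)C[C@H](OC)/C=C\[C@@]1(C)O[C@@H]1CC#C.[K+] | intermediate
40 | open-chain (2Z)-enoate: C1–C7 acyl chain with (6Z)-7-iodo alkene, 4S, 5R (OSiEt3), esterified at O19 of the C8–C24 chain bearing the terminal C8 alkyne | I\C=C(\C)[C@H](O[Si](CC)(CC)CC)[C@@H](C)/C=C(/C)C(=O)O[C@H](/C=C/[C@H]1O[C@@H]1C)[C@H](C)[C@H](O[Si](C)(C)C(C)(C)C)C[C@H](OC)/C=C\[C@@]1(C)O[C@@H]1CC#C | intermediate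
41 | 20-membered 8,9-didehydro macrocycle (2Z,6Z,13Z; C5–OSiEt3; C17–OTBS) | CO[C@@H]1/C=C\[C@@]2(C)O[C@@H]2CC#C\C=C(\C)[C@H](O[Si](CC)(CC)CC)[C@@H](C)/C=C(/C)C(=O)O[C@H](/C=C/[C@H]2O[C@@H]2C)[C@H](C)[C@H](O[Si](C)(C)C(C)(C)C)C1 | intermediate
42 | (2Z,6Z,8Z,13Z)-macrocycle (C5–OSiEt3; C17–OTBS) | CO[C@@H]1/C=C\[C@@]2(C)O[C@@H]2C/C=C\C=C(\C)[C@H](O[Si](CC)(CC)CC)[C@@H](C)/C=C(/C)C(=O)O[C@H](/C=C/[C@H]2O[C@@H]2C)[C@H](C)[C@H](O[Si](C)(C)C(C)(C)C)C1 | intermediate
43 | C5 alcohol of 42 (5R; C17–OTBS) | CO[C@@H]1/C=C\[C@@]2(C)O[C@@H]2C/C=C\C=C(\C)[C@H](O)[C@@H](C)/C=C(/C)C(=O)O[C@H](/C=C/[C@H]2O[C@@H]2C)[C@H](C)[C@H](O[Si](C)(C)C(C)(C)C)C1 | intermediate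
44 | 17-O-tert-butyldimethylsilyl ether of the target | CO[C@@H]1/C=C\[C@@]2(C)O[C@@H]2C/C=C\C=C(\C)C(=O)[C@@H](C)/C=C(/C)C(=O)O[C@H](/C=C/[C@H]2O[C@@H]2C)[C@H](C)[C@H](O[Si](C)(C)C(C)(C)C)C1 | intermediate
45 | CNP0173711.1 (4S,11R,12R,15S,17R,18R,19R,22R,23R; 2Z,6Z,8Z,13Z,20E) | CO[C@@H]1/C=C\[C@@]2(C)O[C@@H]2C/C=C\C=C(\C)C(=O)[C@@H](C)/C=C(/C)C(=O)O[C@H](/C=C/[C@H]2O[C@@H]2C)[C@H](C)[C@H](O)C1 | target

## Step count and least certain steps

Total: 31 steps. Longest linear sequence: 21 steps (steps 1–7, 12–18, 20, 26–31). The enediyne 18 takes 4 steps, the aldehyde 38 takes 5 and the acid 28 takes 1.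

**Step 3 (key step).** The conjugated dienal is a weak heterodienophile, so the cycloaddition may be slow. The enal may compete as an oxadiene or as a carbon dienophile, facial discrimination may be lower than for saturated aldehydes, and the acid unmasking may epimerise C18. Fallback, from 5 back to 7: a boron-mediated syn aldol of 5 with (S)-4-benzyl-3-propanoyloxazolidin-2-one (n-Bu2BOTf, i-Pr2NEt) would give the syn adduct (S)-4-benzyl-3-[(2S,3R,4E,6E)-3-hydroxy-2-methylocta-4,6-dienoyl]oxazolidin-2-one F1. Transamination with MeNHOMe·HCl and Me3Al would give the Weinreb amide F2. Ethynylmagnesium bromide would give the β-hydroxy ynone F3. Conjugate addition of Et2NH followed by acid-induced 6-endo ring closure with loss of the amine would return 7 with the same C18 and C19 configuration.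

**Step 12.** The acetylide addition may stall at the cyclic hemiketal. Enolisation of the lactone or of the ynone may expel the C17 silyloxy group, and a second addition is possible if the mixture warms. Fallback, from 11 back to 21: aminolysis with MeNHOMe·HCl and Me3Al would open the ring to the hydroxy Weinreb amide F4. Silylation with Et3SiCl and imidazole would give the bis-silyl Weinreb amide F5. Addition of 19 to F5 at −78 °C gives 21 directly, with no hemiketal equilibrium.

**Step 16.** One reagent charge must serve two sites. Discrimination between the two olefins of the diene may be incomplete, one site may lag while the other over-oxidises, and facial selectivity may erode at the hindered enyne. Fallback, from 17 back to 24, which decouples the two epoxidations: the Shi epoxidation is applied first to 17 alone to give the epoxy bis-silyl diyne F6. K2CO3/MeOH gives the terminal alkyne F7. Lithiation and addition to 11 give the epoxy hydroxy ynone F8, silylation gives the triethylsilyl ether F9, transfer hydrogenation gives the (15S)-alcohol F10, and methylation (Ag2O/MeI if the oxonium salt harms the epoxide) gives the methyl ether F11. A second Shi epoxidation, now facing only the diene, then gives 24.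

**Step 27.** Ring closure may lose to intermolecular coupling and to oxidative alkyne homocoupling, and the ring strain of the enyne may slow reductive elimination. Fallback, from 26 and 38 back to 41, closing the ring at C2=C3 instead: intermolecular Sonogashira coupling of 26 with 38 (Pd(PPh3)4, CuI, Et3N) would give the open-chain enyne aldehyde F12. Esterification of its C19 hydroxyl with 28 (EDC, DMAP) would give the phosphonate aldehyde F13. Intramolecular Still–Gennari olefination at high dilution (KN(SiMe3)2, 18-crown-6) would give 41.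

**Step 28.** The reduction may go past the diene stage, may open the vinyl epoxides reductively, or may be accompanied by Z-to-E isomerisation. Fallback, from 29 back to 42, avoiding a ring alkyne altogether: rhodium-catalysed trans-hydroboration of the terminal alkyne of 29 with pinacolborane ([Rh(cod)Cl]2, P(i-Pr)3, Et3N) would give the (8Z)-alkenyl pinacolboronate F14. Still–Gennari olefination with 38 would give the open-chain iodoalkene–alkenylboronate F15. Intramolecular Suzuki–Miyaura coupling (Pd(PPh3)4, TlOEt, THF/H2O, high dilution) would form C7–C8 with retention at both olefins and give 42 directly.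

## Further compounds

F1 | step 3 | (S)-4-benzyl-3-[(2S,3R,4E,6E)-3-hydroxy-2-methylocta-4,6-dienoyl]oxazolidin-2-one | C/C=C/C=C/[C@@H](O)[C@H](C)C(=O)N1[C@@H](Cc2ccccc2)COC1=O
F2 | step 3 | (2S,3R,4E,6E)-3-hydroxy-N-methoxy-N,2-dimethylocta-4,6-dienamide | C/C=C/C=C/[C@@H](O)[C@H](C)C(=O)N(C)OC
F3 | step 3 | (4S,5R,6E,8E)-5-hydroxy-4-methyldeca-6,8-dien-1-yn-3-one | C/C=C/C=C/[C@@H](O)[C@H](C)C(=O)C#C
F4 | step 12 | (3R,4S,5R,6E,8E)-3-(tert-butyldimethylsilyloxy)-5-hydroxy-N-methoxy-N,4-dimethyldeca-6,8-dienamide | C/C=C/C=C/[C@@H](O)[C@H](C)[C@H](O[Si](C)(C)C(C)(C)C)CC(=O)N(C)OC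
F5 | step 12 | (3R,4R,5R,6E,8E)-3-(tert-butyldimethylsilyloxy)-N-methoxy-N,4-dimethyl-5-(triethylsilyloxy)deca-6,8-dienamide | C/C=C/C=C/[C@@H](O[Si](CC)(CC)CC)[C@H](C)[C@H](O[Si](C)(C)C(C)(C)C)CC(=O)N(C)OC
F6 | step 16 | triisopropyl{3-[(2R,3R)-3-methyl-3-[(trimethylsilyl)ethynyl]oxiran-2-yl]prop-1-ynyl}silane | C[Si](C)(C)C#C[C@@]1(C)O[C@@H]1CC#C[Si](C(C)C)(C(C)C)C(C)C
F7 | step 16 | {3-[(2R,3R)-3-ethynyl-3-methyloxiran-2-yl]prop-1-ynyl}triisopropylsilane | C#C[C@@]1(C)O[C@@H]1CC#C[Si](C(C)C)(C(C)C)C(C)C
F8 | step 16 | (11R,12R)-11,12-epoxy analogue of 20 (C15 ketone; C19–OH) | C/C=C/C=C/[C@@H](O)[C@H](C)[C@H](O[Si](C)(C)C(C)(C)C)CC(=O)C#C[C@@]1(C)O[C@@H]1CC#C[Si](C(C)C)(C(C)C)C(C)C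
F9 | step 16 | (11R,12R)-11,12-epoxy analogue of 21 (C19–OSiEt3) | C/C=C/C=C/[C@@H](O[Si](CC)(CC)CC)[C@H](C)[C@H](O[Si](C)(C)C(C)(C)C)CC(=O)C#C[C@@]1(C)O[C@@H]1CC#C[Si](C(C)C)(C(C)C)C(C)C
F10 | step 16 | (11R,12R)-11,12-epoxy analogue of 22 (15S alcohol) | C/C=C/C=C/[C@@H](O[Si](CC)(CC)CC)[C@H](C)[C@H](O[Si](C)(C)C(C)(C)C)C[C@H](O)C#C[C@@]1(C)O[C@@H]1CC#C[Si](C(C)C)(C(C)C)C(C)C
F11 | step 16 | (11R,12R)-11,12-epoxy analogue of 23 (15S methyl ether; diene intact) | C/C=C/C=C/[C@@H](O[Si](CC)(CC)CC)[C@H](C)[C@H](O[Si](C)(C)C(C)(C)C)C[C@H](OC)C#C[C@@]1(C)O[C@@H]1CC#C[Si](C(C)C)(C(C)C)C(C)C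
F12 | step 27 | open-chain C3–C24 enyne aldehyde (C7–C8 bond formed; C19–OH; C5–OSiEt3; C17–OTBS) | C[C@H]1O[C@@H]1/C=C/[C@@H](O)[C@H](C)[C@H](O[Si](C)(C)C(C)(C)C)C[C@H](OC)/C=C\[C@@]1(C)O[C@@H]1CC#C\C=C(\C)[C@H](O[Si](CC)(CC)CC)[C@@H](C)C=O
F13 | step 27 | C19 2-[bis(2,2,2-trifluoroethoxy)phosphoryl]propanoate of F12 | C[C@H]1O[C@@H]1/C=C/[C@@H](OC(=O)C(C)P(=O)(OCC(F)(F)F)OCC(F)(F)F)[C@H](C)[C@H](O[Si](C)(C)C(C)(C)C)C[C@H](OC)/C=C\[C@@]1(C)O[C@@H]1CC#C\C=C(\C)[C@H](O[Si](CC)(CC)CC)[C@@H](C)C=O
F14 | step 28 | (8Z)-alkenyl pinacolboronate derived from 29 | C[C@H]1O[C@@H]1/C=C/[C@@H](OC(=O)C(C)P(=O)(OCC(F)(F)F)OCC(F)(F)F)[C@H](C)[C@H](O[Si](C)(C)C(C)(C)C)C[C@H](OC)/C=C\[C@@]1(C)O[C@@H]1C/C=C\B1OC(C)(C)C(C)(C)O1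
F15 | step 28 | open-chain (2Z)-enoate with C7 iodoalkene and (8Z)-alkenyl pinacolboronate | I\C=C(\C)[C@H](O[Si](CC)(CC)CC)[C@@H](C)/C=C(/C)C(=O)O[C@H](/C=C/[C@H]1O[C@@H]1C)[C@H](C)[C@H](O[Si](C)(C)C(C)(C)C)C[C@H](OC)/C=C\[C@@]1(C)O[C@@H]1C/C=C\B1OC(C)(C)C(C)(C)O1
A1 | alternative 1 | acyclic diphenylsilylene-bridged diene (C8–C20; C12 and C15 vinyl carbinols joined through O–SiPh2–O) | I/C=C\C[C@H](OS(C)(=O)=O)[C@@](C)(C=C)O[Si](c1ccccc1)(c1ccccc1)O[C@@H](C[C@@H](O[Si](C)(C)C(C)(C)C)[C@@H](C)[C@H](OCc1ccc(OC)cc1)CO[Si](C)(C)C(C)(C)C)C=C
A2 | alternative 1 | seven-membered cyclic silaketal containing Z C13=C14 (C8–C20) | I/C=C\C[C@H](OS(C)(=O)=O)[C@]1(C)O[Si](c2ccccc2)(c2ccccc2)O[C@@H](C[C@@H](O[Si](C)(C)C(C)(C)C)[C@@H](C)[C@H](OCc2ccc(OC)cc2)CO[Si](C)(C)C(C)(C)C)/C=C\1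
A3 | alternative 2 | ester-linked diyne with methyl-capped alkynes at C8 and C9 (C17 triethylsilyl ether) | CC#C\C=C(\C)C(=O)[C@@H](C)/C=C(/C)C(=O)O[C@H](/C=C/[C@H]1O[C@@H]1C)[C@H](C)[C@H](O[Si](CC)(CC)CC)C[C@H](OC)/C=C\[C@@]1(C)O[C@@H]1CC#CC
A4 | alternative 2 | 8,9-didehydro macrocycle (ring enyne), C17 triethylsilyl ether | CO[C@@H]1/C=C\[C@@]2(C)O[C@@H]2CC#C\C=C(\C)C(=O)[C@@H](C)/C=C(/C)C(=O)O[C@H](/C=C/[C@H]2O[C@@H]2C)[C@H](C)[C@H](O[Si](CC)(CC)CC)C1
A5 | alternative 3 | (1Z)-1-iodo-2,4-dimethylhexa-1,5-dien-3-yl 2-methylprop-2-enoate (configured as in A6) | C=C(C)C(=O)O[C@H](/C(C)=C\I)[C@@H](C)C=C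
A6 | alternative 3 | 6-[(Z)-1-iodoprop-1-en-2-yl]-3,5-dimethyl-5,6-dihydropyran-2-one (C1–C7 lactone) | O=C1O[C@H](/C(C)=C\I)[C@@H](C)C=C1C
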